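Theta's 3.00 equiv of reagent is one equivalent more than the two that carry each substrate to bis adduct.

| flask | substrate | reagent | remark | time |
|---|---|---|---|---|
| north | 1.5 mM | 4 equiv | run made earlier |  |
| west | 0.50 mM | 4 equiv | run made earlier |  |
| delta | 1.0 mM | 4.00 equiv |  | 4.0 min |
| theta | 1.0 mM | 3.00 equiv |  | 4.0 min |

- north (time / min: bis adduct / %, first product / %): 0.667: 74.5, 1.4; 1.33: 63.2, 0; 2.00: 50.9, 0; 2.50: 44.0, 0.5
- west (time / min: bis adduct / %, first product / %): 0.333: 40.6, 9.5; 0.833: 67.6, 4.6; 1.50: 76.2, 1.4; 2.50: 73.1, 0.8

(standard deviation of a reading: 0.3 percentage points)

- which of these holds the largest part of the substrate at the end of delta (first product / substrate / bis adduct / triple product)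
- which of these holds the largest part of the substrate at the end of theta (first product / substrate / bis adduct / triple product)
- bis adduct at the end of theta, in percent of the substrate charged

Substrate, charged in the smaller amount, is the limiting reagent, so you keep the books in fractions of its charge. The first entry is one reagent for first product and the second is one more for bis adduct. North's first product reads 0 % at 1.33 min, so as an estimate you close these two entries at the start. The last entry is one reagent for each substrate going from bis adduct to triple product. With b the fraction in bis adduct, the reagent left is b in theta and one plus b in north and delta.

Bis adduct is lost at k times reagent times b. In north, the logarithm of (one plus b)/b then climbs in step with time, and the fall from 63.2 % to 44.0 % reads k as 0.135 /mM/min. For 1.0 mM and 4.0 min, k times charge times time is 0.540; call this the reagent clock.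

My reckoning starts b at one. In theta, the reciprocal of b rises by the clock, giving 64.9 % bis adduct. In delta, (one plus b)/b starts at two and grows by the exponential of the clock, giving 41.1 % bis adduct, so my reckoning puts more triple product than bis adduct in delta.

The forecast, made on a reckoning of its own and not on mine, said triple product for delta, and for theta bis adduct at 65 %, reasoning that in theta “only about 1 mM reagent remains”.

The flask gives 58.0 % triple product and 41.9 % bis adduct in delta, and 63.6 % bis adduct and 35.7 % triple product in theta. The forecast held.

    substrate + reagent → first product + by-product (k = 30.0 /M/s)
    reagent + bis adduct → triple product + by-product (k = 2.30 /M/s)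
    reagent + first product → bis adduct + by-product (k = 120 /M/s)
    substrate ⇌ dormant form (K = 0.440, k = 0.250 /s)

Theta's end also holds 0.389 % substrate, 0.118 % first product and 0.175 % dormant form, together far less than its 63.6 % bis adduct. The neighbour flask repeats theta with 0.60 mM of substrate at the same equivalents, so its spare stays one equivalent while its clock drops to 0.324, which gives 75.5 % bis adduct. The neighbour flask ends with 72.3 % bis adduct and 24.8 % triple product. Beside these it holds 1.61 % substrate, 0.487 % first product and 0.721 % dormant form.

(The runs come from a simulation with made-up constants; the scatter is artificial.)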